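**Remark on the chemistry:** Isoirigenin has no stereocentre and the C3–C1′ bond rotates freely, so it is achiral and there is no enantiomer to select. Compounds 1 and 4 are taken as catalogue compounds.

## Retrosynthetic overview

1. Isoirigenin 9 ⇐ tribenzyl ether 8 by global hydrogenolysis.
2. 8 ⇐ 2′-hydroxychalcone 6. The C3–C1′ bond of the 3-aryl-4H-chromen-4-one (aryl on C3, not C2) is made by an oxidative 1,2-shift of ring B from Cβ to Cα, the laboratory copy of the 2→3 aryl migration of isoflavone synthase. The freed C2 carbon then closes ring C (O1–C2).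
3. 6 ⇐ acetophenone 3 + aldehyde 5 (Claisen–Schmidt); 5 ⇐ 4 by O-benzylation.
4. 3 ⇐ 1 by ortho-iodination and Cu-mediated methoxylation. The OMe is placed beside the only free OH, so ring closure can only give the 8-methoxy (not the 6-methoxy) pattern.
5. Ring order: rings A and B are bought; ring C (pyranone) is closed in the key step.

Key step: step 5

## Route

Step 1
Reactants: 1 1-[2,4-bis(benzyloxy)-6-hydroxyphenyl]ethan-1-one
Product: 2 1-[4,6-bis(benzyloxy)-2-hydroxy-3-iodophenyl]ethan-1-one
Conditions: NIS (1.05 equiv), TFA (cat.), MeCN, 0 °C → rt, dark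
Reagents that add atoms: N-iodosuccinimide, O=C1CCC(=O)N1I
Why: Electrophilic aromatic iodination, which in 2-hydroxy-4,6-dialkoxyacetophenones should go to C3 (ortho to the free phenol, para to the 6-benzyloxy group) rather than to C5, which is flanked by two benzyloxy groups.

Step 2
Reactants: 2 1-[4,6-bis(benzyloxy)-2-hydroxy-3-iodophenyl]ethan-1-one
Product: 3 1-[4,6-bis(benzyloxy)-2-hydroxy-3-methoxyphenyl]ethan-1-one
Conditions: NaOMe (25% in MeOH, 6 equiv), CuI (0.3 equiv), DMF, 105 °C, Ar
Reagents that add atoms: sodium methoxide, [Na+].[O-]C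
Why: Ullmann-type copper-mediated methoxylation of an ortho-halophenol, a substitution that tolerates the free phenoxide, the benzyl ethers and the acetyl group, which is deactivated as a vinylogous carboxylate.

Step 3
Reactants: 4 3-hydroxy-4,5-dimethoxybenzaldehyde
Product: 5 3-(benzyloxy)-4,5-dimethoxybenzaldehyde
Conditions: BnBr (1.1 equiv), K2CO3 (1.5 equiv), DMF, 50 °C
Reagents that add atoms: benzyl bromide, BrCc1ccccc1
Why: Williamson ether synthesis on the only phenol, which masks it against the oxidant of step 5 with a group that leaves together with the ring-A benzyl ethers.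

Step 4
Reactants: 3 1-[4,6-bis(benzyloxy)-2-hydroxy-3-methoxyphenyl]ethan-1-one; 5 3-(benzyloxy)-4,5-dimethoxybenzaldehyde
Product: 6 (E)-1-[4,6-bis(benzyloxy)-2-hydroxy-3-methoxyphenyl]-3-[3-(benzyloxy)-4,5-dimethoxyphenyl]prop-2-en-1-one
Conditions: 50% aq KOH (excess), EtOH/THF, rt; then cold 1 M HCl to pH 5, rapid filtration
Reagents that add atoms: none
Why: Claisen–Schmidt aldol condensation of a methyl ketone with a non-enolisable aldehyde, in which E1cB dehydration gives the conjugated E-alkene and a cold, brief work-up should keep the chalcone from closing to the flavanone.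

Step 5
Reactants: 6 (E)-1-[4,6-bis(benzyloxy)-2-hydroxy-3-methoxyphenyl]-3-[3-(benzyloxy)-4,5-dimethoxyphenyl]prop-2-en-1-one
Product: 8 5,7-bis(benzyloxy)-3-[3-(benzyloxy)-4,5-dimethoxyphenyl]-8-methoxy-4H-chromen-4-one, via dimethyl acetal 7 (not isolated)
Conditions: Tl(NO3)3·3H2O (1.2 equiv), MeOH/HC(OMe)3/CH2Cl2, rt; filter off TlNO3; then 10% aq HCl, 55 °C
Reagents that add atoms: methanol, CO (its methoxy groups stand only in intermediate 7 and leave again on ring closure)
Why: Tl(III) adds to the enone C=C with methanol (oxythallation: Tl on Cα, OMe on the benzylic Cβ), and heterolysis of the weak C–Tl bond is assisted by ring B, which bridges as a phenonium ion and shifts from Cβ to Cα while Tl(III) leaves as Tl(I); the Cβ oxocarbenium ion left behind is trapped by methanol as acetal 7. This is the thallium(III) nitrate oxidative rearrangement of 2′-hydroxychalcones, the laboratory counterpart of the 2→3 aryl shift by which isoflavone synthase turns a flavanone into an isoflavone, and 2′-hydroxy-4′,6′-dialkoxychalcones are an established substrate class for it. On acidification the acetal ionises, the 2′-OH adds to the oxocarbenium carbon (6-exo-trig O-cyclisation that forms O1–C2) and loss of the second methanol gives the 4H-pyran-4-one ring C. No stereocentre remains, because the racemic centre of 7 becomes the sp2 carbon C3 of 8. The step needs aryl migration to outrun aurone or flavanone formation, and the 4-OMe para to the migrating carbon of ring B together with the trapping solvent (MeOH/orthoformate) should secure it. It also needs closure on the correct oxygen, and since the other ortho oxygen is benzylated only the OH next to the methoxy group can close, which fixes the 8-methoxy pattern.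

Step 6
Reactants: 8 5,7-bis(benzyloxy)-3-[3-(benzyloxy)-4,5-dimethoxyphenyl]-8-methoxy-4H-chromen-4-one
Product: 9 isoirigenin, 5,7-dihydroxy-3-(3-hydroxy-4,5-dimethoxyphenyl)-8-methoxy-4H-chromen-4-one
Conditions: H2 (1 atm), 10% Pd/C, THF/MeOH, rt, stopped at full debenzylation
Reagents that add atoms: none
Why: Catalytic hydrogenolysis should cleave the three aryl benzyl ethers while the methyl ethers and the conjugated C2=C3 bond of the chromone persist, and the neutral medium avoids the base-induced ring opening and reclosure (Wessely–Moser type) that would move the 8-methoxy group to C6.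

## Compound list

1 | 1-[2,4-bis(benzyloxy)-6-hydroxyphenyl]ethan-1-one | CC(=O)c1c(O)cc(OCc2ccccc2)cc1OCc1ccccc1 | starting material
2 | 1-[4,6-bis(benzyloxy)-2-hydroxy-3-iodophenyl]ethan-1-one | CC(=O)c1c(O)c(I)c(OCc2ccccc2)cc1OCc1ccccc1 | intermediate
3 | 1-[4,6-bis(benzyloxy)-2-hydroxy-3-methoxyphenyl]ethan-1-one | CC(=O)c1c(O)c(OC)c(OCc2ccccc2)cc1OCc1ccccc1 | intermediate
4 | 3-hydroxy-4,5-dimethoxybenzaldehyde | COc1cc(C=O)cc(O)c1OC | starting material
5 | 3-(benzyloxy)-4,5-dimethoxybenzaldehyde | COc1cc(C=O)cc(OCc2ccccc2)c1OC | intermediate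
6 | (E)-1-[4,6-bis(benzyloxy)-2-hydroxy-3-methoxyphenyl]-3-[3-(benzyloxy)-4,5-dimethoxyphenyl]prop-2-en-1-one | COc1cc(/C=C/C(=O)c2c(O)c(OC)c(OCc3ccccc3)cc2OCc2ccccc2)cc(OCc2ccccc2)c1OC | intermediate
7 | 1-[4,6-bis(benzyloxy)-2-hydroxy-3-methoxyphenyl]-2-[3-(benzyloxy)-4,5-dimethoxyphenyl]-3,3-dimethoxypropan-1-one (racemic) | COc1cc(C(C(OC)OC)C(=O)c2c(O)c(OC)c(OCc3ccccc3)cc2OCc2ccccc2)cc(OCc2ccccc2)c1OC | intermediate (not isolated)
8 | 5,7-bis(benzyloxy)-3-[3-(benzyloxy)-4,5-dimethoxyphenyl]-8-methoxy-4H-chromen-4-one | COc1cc(-c2coc3c(OC)c(OCc4ccccc4)cc(OCc4ccccc4)c3c2=O)cc(OCc2ccccc2)c1OC | intermediate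
9 | isoirigenin, 5,7-dihydroxy-3-(3-hydroxy-4,5-dimethoxyphenyl)-8-methoxy-4H-chromen-4-one | COc1cc(-c2coc3c(OC)c(O)cc(O)c3c2=O)cc(O)c1OC | target

## Summary

Total step count: 6. Longest linear sequence: 5 (steps 1, 2, 4, 5, 6); step 3 is a one-step branch.

Steps most likely to fail:

**1. Step 5 (key step).** What may go wrong:
- acid-induced closure of the chalcone to the flavanone before oxythallation;
- oxidation or thallation of the very electron-rich ring A;
- too slow a migration of the 3,4,5-trioxygenated ring B, which would divert material to aurone-type products;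
- partial loss of the peri 5-O-benzyl group in the warm acid, which is harmless because step 6 removes it anyway.

Thallium salts are highly toxic and must be removed completely before step 6.

Fallback, a 1,2-acyl shift in place of the aryl shift: it sets out from 6 and comes back at 8. O-Alkylation of 6 with MOMCl/NaH in THF at 0 °C should give the 2′-O-methoxymethyl chalcone F1. Weitz–Scheffer epoxidation (30% H2O2, aq NaOH, MeOH/THF, 0 °C → rt) should give the racemic trans-epoxide F2. BF3·OEt2 in CH2Cl2 at −20 °C should open the epoxide at the benzylic carbon with Meinwald-type migration of the aroyl group, giving the racemic α-formyl ketone F3. Brief warming with HCl in MeOH should remove the MOM group and cyclodehydrate to 8.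

**2. Step 2.** What may go wrong:
- hydrodeiodination instead of substitution;
- slow C–O coupling at a carbon flanked by two oxygen substituents;
- base-induced condensation of the acetyl group at 105 °C.

Fallback, which also bypasses step 1 should its regioselectivity be imperfect: it sets out from 1 and comes back at 3. Magnesium-mediated ortho-formylation (MgCl2, Et3N, paraformaldehyde, MeCN, reflux) can only occur at the single free position ortho to the phenol and should give the salicylaldehyde F4. Dakin oxidation (H2O2, NaOH, THF/H2O, 0 °C, the aldehyde reacting ahead of the hindered ketone) should give the catechol F5. Methylation of the non-chelated 3-OH (MeI 1.0 equiv, K2CO3, acetone, rt) should give 3, the chelated 2-OH staying free.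

**3. Step 6.** What may go wrong:
- saturation of the C2=C3 bond to the isoflavanone on prolonged hydrogenation;
- stalling of the catalyst by traces of thallium or iodide, which would leave the 5-O-benzyl group in place.

Fallback, non-reductive: it sets out from 8 and comes back directly at 9. BCl3 with pentamethylbenzene as cation scavenger in CH2Cl2 at −78 °C should cleave the benzyl ethers in preference to the methyl ethers; no new compound is made (F0).

## Further compounds

F1 | step 5 | (E)-1-[4,6-bis(benzyloxy)-3-methoxy-2-(methoxymethoxy)phenyl]-3-[3-(benzyloxy)-4,5-dimethoxyphenyl]prop-2-en-1-one | COCOc1c(OC)c(OCc2ccccc2)cc(OCc2ccccc2)c1C(=O)/C=C/c1cc(OC)c(OC)c(OCc2ccccc2)c1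
F2 | step 5 | [4,6-bis(benzyloxy)-3-methoxy-2-(methoxymethoxy)phenyl]{trans-3-[3-(benzyloxy)-4,5-dimethoxyphenyl]oxiran-2-yl}methanone (racemic, one enantiomer drawn) | COCOc1c(OC)c(OCc2ccccc2)cc(OCc2ccccc2)c1C(=O)[C@@H]1O[C@H]1c1cc(OC)c(OC)c(OCc2ccccc2)c1
F3 | step 5 | 3-[4,6-bis(benzyloxy)-3-methoxy-2-(methoxymethoxy)phenyl]-2-[3-(benzyloxy)-4,5-dimethoxyphenyl]-3-oxopropanal (racemic) | COCOc1c(OC)c(OCc2ccccc2)cc(OCc2ccccc2)c1C(=O)C(C=O)c1cc(OC)c(OC)c(OCc2ccccc2)c1
F4 | step 2 | 3-acetyl-4,6-bis(benzyloxy)-2-hydroxybenzaldehyde | CC(=O)c1c(O)c(C=O)c(OCc2ccccc2)cc1OCc1ccccc1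
F5 | step 2 | 1-[4,6-bis(benzyloxy)-2,3-dihydroxyphenyl]ethan-1-one | CC(=O)c1c(O)c(O)c(OCc2ccccc2)cc1OCc1ccccc1
F0 | step 6 | none | none
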